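## Retrosynthetic overview

1. The last bond cut is C10–C11: an enantioconvergent nickel-catalysed reductive cross-coupling joins the pyranone-stabilised secondary radical from chloride 11 (ring A half) to alkenyl iodide 19 (ring B half) and sets C10.
2. Iodide 19 comes from a vinylogous Mukaiyama aldol (C15–C16) of silyl dienol ether 6 with aldehyde 17, then acetylation. Aldehyde 17 comes from an L-proline cross-aldol (C13–C14) of propanal with (E)-3-iodo-2-methylpropenal, made from propargyl alcohol.
3. Chloride 11 comes from lateral chlorination of alcohol 8, which is made by a catalytic asymmetric vinylogous aldol (C3–C4) of the same dienol ether 6 with propanal.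
4. Rings: there is one ring-forming step only, pyranone 4 from pentan-3-one and propanoic acid (step 1). It is elaborated on one ethyl group to give ring B and on both ethyl groups to give ring A; no ring is closed later.

Assumption: chain locants run from the hydroxypentyl methyl (C1) through ring A (C5–C9), the linker (C10–C16) and ring B (C17–C21) to the ethyl terminus (C22, C23). On this numbering the target SMILES reads 3S,4S,10S,11E,13R,14R,15R,16R.

## Route

Step 1
Reactants: 1 pentan-3-one; 2 propanoic acid (2 equiv)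
Product: 4 2,6-diethyl-3,5-dimethyl-4H-pyran-4-one, via 4,6-dimethylnonane-3,5,7-trione 3 (not isolated)
Conditions: polyphosphoric acid, 150 °C
Reagents that add atoms: none
Why: Polyphosphoric acid activates propanoic acid as a mixed anhydride that C-acylates both α-carbons of the ketone (acid-mediated enol acylation), and the resulting 1,3,5-triketone cyclodehydrates to the fully substituted γ-pyranone, with no stereocentre formed.

Step 2
Reactants: 4 2,6-diethyl-3,5-dimethyl-4H-pyran-4-one
Product: 6 tert-butyl{[(2Z)-6-ethyl-2-ethylidene-3,5-dimethyl-2H-pyran-4-yl]oxy}dimethylsilane, via lithium dienolate 5 (not isolated)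
Conditions: LiN(SiMe3)2 (1.05 equiv), THF, −78 °C; then t-BuMe2SiOTf, −78 to 0 °C; pentane, filtration, bulb-to-bulb distillation
Reagents that add atoms: tert-butyldimethylsilyl trifluoromethanesulfonate, CC(C)(C)[Si](C)(C)OS(=O)(=O)C(F)(F)F
Why: Lateral (vinylogous) deprotonation of an ethyl CH2, the only enolisable position of the pyranone, gives the extended dienolate, which the hard silyl triflate traps on oxygen, and the ethylidene methyl lies cis to the ring oxygen (Z) to avoid allylic strain with the neighbouring ring methyl.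

Step 3
Reactants: 6 tert-butyl{[(2Z)-6-ethyl-2-ethylidene-3,5-dimethyl-2H-pyran-4-yl]oxy}dimethylsilane (1.2 equiv); 7 propanal
Product: 8 2-ethyl-6-[(2S,3S)-3-hydroxypentan-2-yl]-3,5-dimethyl-4H-pyran-4-one
Conditions: SiCl4 (1.1 equiv), (R,R)-N,N'-bis[3,5-dimethyl-4-oxido-4,5-dihydro-3H-dinaphtho[2,1-d:1',2'-f][1,3,2]diazaphosphepin-4-yl]-N,N'-dimethylpentane-1,5-diamine (C51H52N6O2P2, 5 mol %), Bu4NI (10 mol %), i-Pr2NEt (10 mol %), CH2Cl2, −78 °C; aq. NaHCO3
Reagents that add atoms: none
Why: Proposed new method: the cationic trichlorosilyl–bisphosphoramide complex binds propanal and exposes its Re face to the exocyclic carbon of 6 in an open transition state that turns the aldehyde chain away from the ring methyl, so C3 (S) and, through anti addition, C4 (S) are set together as they are for γ-methyl silyl dienol ethers in the closest known reaction, the Lewis-base-catalysed SiCl4 vinylogous Mukaiyama aldol, and the mirror-image catalyst is used if a test run shows the opposite facial sense.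

Step 4
Reactants: 8 2-ethyl-6-[(2S,3S)-3-hydroxypentan-2-yl]-3,5-dimethyl-4H-pyran-4-one
Product: 11 2-[(1RS)-1-chloroethyl]-6-[(2S,3S)-3-hydroxypentan-2-yl]-3,5-dimethyl-4H-pyran-4-one, via bis-silyl dienol ether 9 (not isolated), via chloro silyl ether 10 (not isolated)
Conditions: Me3SiOTf (2.2 equiv), Et3N (2.4 equiv), CH2Cl2, 0 °C; then N-chlorosuccinimide (1.1 equiv), −78 to −20 °C; then 0.5 M HCl, THF, 0 °C
Reagents that add atoms: N-chlorosuccinimide, O=C1CCC(=O)N1Cl
Why: O-Silylation gives a 4-silyloxypyrylium ion that Et3N deprotonates only at the unbranched ethyl group (the branched side would give a tetrasubstituted exocyclic alkene with severe allylic strain), N-chlorosuccinimide then chlorinates the exocyclic carbon with rearomatisation (soft enolisation followed by electrophilic halogenation of a silyl dienol ether) and the acid work-up frees O3, while the new C–Cl centre forms as both epimers, which is harmless because step 11 passes through a planar radical.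

Step 5
Reactants: 12 prop-2-yn-1-ol
Product: 14 (2E)-3-iodo-2-methylprop-2-en-1-ol, via alkenylalane 13 (not isolated)
Conditions: AlMe3 (3 equiv), Cp2ZrCl2 (0.25 equiv), CH2Cl2, 0 °C to rt; then I2, THF, −30 to 0 °C; aq. Na2S2O3/NaHCO3
Reagents that add atoms: trimethylaluminium, C[Al](C)C; iodine, II
Why: Zirconocene-catalysed syn-carboalumination (Negishi carboalumination) places methyl on the internal and aluminium on the terminal alkyne carbon, and iodinolysis of the C–Al bond with retention gives the E alkenyl iodide.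

Step 6
Reactants: 14 (2E)-3-iodo-2-methylprop-2-en-1-ol
Product: 15 (2E)-3-iodo-2-methylprop-2-enal
Conditions: MnO2 (15 equiv), CH2Cl2, rt
Reagents that add atoms: none
Why: Heterogeneous MnO2 oxidises the allylic alcohol to the enal under neutral conditions (allylic alcohol oxidation) without E/Z isomerisation or loss of iodide.

Step 7
Reactants: 15 (2E)-3-iodo-2-methylprop-2-enal; 7 propanal
Product: 16 (2S,3R,4E)-3-hydroxy-5-iodo-2,4-dimethylpent-4-enal
Conditions: L-proline ((S)-pyrrolidine-2-carboxylic acid, 20 mol %), DMF, 4 °C; 7 added by syringe pump over 24 h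
Reagents that add atoms: none
Why: The E enamine formed from L-proline and propanal adds through the hydrogen-bonded Houk–List transition state to the Re face of the non-enolisable enal 15 (proline-catalysed direct cross-aldol of aldehydes), one molecule of each aldehyde combining without loss of atoms to give the anti aldol that carries the C13 (R) and C14 (S, target numbering) configurations, while slow addition of 7 to 15, which is kept in slight excess and recovered, suppresses the self-aldol of propanal.

Step 8
Reactants: 16 (2S,3R,4E)-3-hydroxy-5-iodo-2,4-dimethylpent-4-enal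
Product: 17 (2S,3R,4E)-5-iodo-2,4-dimethyl-1-oxopent-4-en-3-yl propanoate
Conditions: EtCOCl (1.2 equiv), pyridine (2 equiv), CH2Cl2, −20 °C
Reagents that add atoms: propanoyl chloride, CCC(=O)Cl
Why: O-Acylation of the secondary allylic alcohol by the acylpyridinium ion is faster at −20 °C than enolisation of the aldehyde, so the propanoate goes onto O13 before the second hydroxyl exists and without β-elimination or epimerisation at C14 (nucleophile-assisted esterification).

Step 9
Reactants: 17 (2S,3R,4E)-5-iodo-2,4-dimethyl-1-oxopent-4-en-3-yl propanoate; 6 tert-butyl{[(2Z)-6-ethyl-2-ethylidene-3,5-dimethyl-2H-pyran-4-yl]oxy}dimethylsilane (1.5 equiv)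
Product: 18 (1E,3R,4R,5R,6R)-6-(6-ethyl-3,5-dimethyl-4-oxo-4H-pyran-2-yl)-5-hydroxy-1-iodo-2,4-dimethylhept-1-en-3-yl propanoate
Conditions: BF3·OEt2 (2.2 equiv), CH2Cl2, −78 °C; aq. NaHCO3
Reagents that add atoms: none
Why: In this open-transition-state vinylogous Mukaiyama aldol the BF3-bound aldehyde is attacked under Felkin control from C14 and 1,3-anti control from the C13 acyloxy dipole, which reinforce each other for a 2,3-anti aldehyde and give C15 (R) with 14,15-syn and 13,15-anti relationships, while the Z ethylidene terminus is expected, by analogy with γ-methyl dienol ethers and not yet tested on this dienol ether, to add anti-selectively with the aldehyde chain turned away from the ring methyl, setting C16 (R) as the pyranone rearomatises.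

Step 10
Reactants: 18 (1E,3R,4R,5R,6R)-6-(6-ethyl-3,5-dimethyl-4-oxo-4H-pyran-2-yl)-5-hydroxy-1-iodo-2,4-dimethylhept-1-en-3-yl propanoate
Product: 19 (1E,3R,4R,5R,6R)-5-acetoxy-6-(6-ethyl-3,5-dimethyl-4-oxo-4H-pyran-2-yl)-1-iodo-2,4-dimethylhept-1-en-3-yl propanoate
Conditions: Ac2O, pyridine, 4-(dimethylamino)pyridine (10 mol %), CH2Cl2, 0 °C
Reagents that add atoms: acetic anhydride, CC(=O)OC(C)=O
Why: Nucleophile-catalysed acetylation of the only free hydroxyl (O15) at 0 °C outruns 1,3-migration of the neighbouring propanoate, so the two different esters end on the correct oxygens and no stereocentre is touched.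

Step 11
Reactants: 11 2-[(1RS)-1-chloroethyl]-6-[(2S,3S)-3-hydroxypentan-2-yl]-3,5-dimethyl-4H-pyran-4-one (1.5 equiv); 19 (1E,3R,4R,5R,6R)-5-acetoxy-6-(6-ethyl-3,5-dimethyl-4-oxo-4H-pyran-2-yl)-1-iodo-2,4-dimethylhept-1-en-3-yl propanoate
Product: 20 (2S,3E,5R,6R,7R,8R)-7-acetoxy-8-(6-ethyl-3,5-dimethyl-4-oxo-4H-pyran-2-yl)-2-{6-[(2S,3S)-3-hydroxypentan-2-yl]-3,5-dimethyl-4-oxo-4H-pyran-2-yl}-4,6-dimethylnon-3-en-5-yl propanoate (CNP0265513.1)
Conditions: NiCl2·MeOCH2CH2OMe (10 mol %), (3aR,3a'R,8aS,8a'S)-2,2'-(cyclopropane-1,1-diyl)bis(3a,8a-dihydro-8H-indeno[1,2-d]oxazole) (11 mol %), Mn powder (3 equiv), NaI (0.5 equiv), N,N-dimethylacetamide, 0 °C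
Reagents that add atoms: none
Why: Proposed new method: zerovalent nickel inserts into the C–I bond of 19, halogen-atom abstraction from 11 by monovalent nickel gives a planar pyranone-stabilised (vinylogous α-oxo) secondary radical that erases the C10 configuration, and ligand-controlled capture of this radical by the divalent alkenylnickel species followed by reductive elimination from trivalent nickel forms C10–C11 with 10S and retained E geometry, by analogy with the closest known reaction, the nickel/bis(oxazoline)-catalysed enantioconvergent reductive cross-coupling of 1-arylethyl chlorides with alkenyl bromides, the mirror-image ligand being used if a model coupling shows the opposite sense.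

## Compound list

1 | pentan-3-one | CCC(=O)CC | starting material
2 | propanoic acid | CCC(=O)O | starting material
3 | 4,6-dimethylnonane-3,5,7-trione (stereoisomer and tautomer mixture, not isolated) | CCC(=O)C(C)C(=O)C(C)C(=O)CC | intermediate
4 | 2,6-diethyl-3,5-dimethyl-4H-pyran-4-one | CCc1oc(CC)c(C)c(=O)c1C | intermediate
5 | lithium (2Z)-6-ethyl-2-ethylidene-3,5-dimethyl-2H-pyran-4-olate (not isolated) | C/C=C1\OC(CC)=C(C)C([O-])=C1C.[Li+] | intermediate
6 | tert-butyl{[(2Z)-6-ethyl-2-ethylidene-3,5-dimethyl-2H-pyran-4-yl]oxy}dimethylsilane | C/C=C1\OC(CC)=C(C)C(O[Si](C)(C)C(C)(C)C)=C1C | intermediate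
7 | propanal | CCC=O | starting material
8 | 2-ethyl-6-[(2S,3S)-3-hydroxypentan-2-yl]-3,5-dimethyl-4H-pyran-4-one | CCc1oc([C@@H](C)[C@@H](O)CC)c(C)c(=O)c1C | intermediate
9 | {[(2Z)-2-ethylidene-3,5-dimethyl-6-[(2S,3S)-3-(trimethylsilyloxy)pentan-2-yl]-2H-pyran-4-yl]oxy}trimethylsilane (not isolated) | C/C=C1\OC([C@@H](C)[C@@H](O[Si](C)(C)C)CC)=C(C)C(O[Si](C)(C)C)=C1C | intermediate
10 | 2-(1-chloroethyl)-3,5-dimethyl-6-[(2S,3S)-3-(trimethylsilyloxy)pentan-2-yl]-4H-pyran-4-one (both epimers at the chloro carbon, not isolated) | CC(Cl)c1oc([C@@H](C)[C@@H](O[Si](C)(C)C)CC)c(C)c(=O)c1C | intermediate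
11 | 2-[(1RS)-1-chloroethyl]-6-[(2S,3S)-3-hydroxypentan-2-yl]-3,5-dimethyl-4H-pyran-4-one (both epimers at the chloro carbon) | CC(Cl)c1oc([C@@H](C)[C@@H](O)CC)c(C)c(=O)c1C | intermediate
12 | prop-2-yn-1-ol | C#CCO | starting material
13 | dimethylaluminium (2E)-3-(dimethylalumanyl)-2-methylprop-2-en-1-olate (not isolated) | C[Al](C)OC/C(C)=C/[Al](C)C | intermediate
14 | (2E)-3-iodo-2-methylprop-2-en-1-ol | OC/C(C)=C/I | intermediate
15 | (2E)-3-iodo-2-methylprop-2-enal | O=C/C(C)=C/I | intermediate
16 | (2S,3R,4E)-3-hydroxy-5-iodo-2,4-dimethylpent-4-enal | O[C@@H](/C(C)=C/I)[C@H](C)C=O | intermediate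
17 | (2S,3R,4E)-5-iodo-2,4-dimethyl-1-oxopent-4-en-3-yl propanoate | CCC(=O)O[C@@H](/C(C)=C/I)[C@H](C)C=O | intermediate
18 | (1E,3R,4R,5R,6R)-6-(6-ethyl-3,5-dimethyl-4-oxo-4H-pyran-2-yl)-5-hydroxy-1-iodo-2,4-dimethylhept-1-en-3-yl propanoate | CCC(=O)O[C@@H](/C(C)=C/I)[C@H](C)[C@@H](O)[C@@H](C)c1oc(CC)c(C)c(=O)c1C | intermediate
19 | (1E,3R,4R,5R,6R)-5-acetoxy-6-(6-ethyl-3,5-dimethyl-4-oxo-4H-pyran-2-yl)-1-iodo-2,4-dimethylhept-1-en-3-yl propanoate | CCC(=O)O[C@@H](/C(C)=C/I)[C@H](C)[C@@H](OC(C)=O)[C@@H](C)c1oc(CC)c(C)c(=O)c1C | intermediate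
20 | (2S,3E,5R,6R,7R,8R)-7-acetoxy-8-(6-ethyl-3,5-dimethyl-4-oxo-4H-pyran-2-yl)-2-{6-[(2S,3S)-3-hydroxypentan-2-yl]-3,5-dimethyl-4-oxo-4H-pyran-2-yl}-4,6-dimethylnon-3-en-5-yl propanoate (CNP0265513.1) | CCC(=O)O[C@@H](/C(C)=C/[C@H](C)c1oc([C@@H](C)[C@@H](O)CC)c(C)c(=O)c1C)[C@H](C)[C@@H](OC(C)=O)[C@@H](C)c1oc(CC)c(C)c(=O)c1C | target

## Step count and risk

Total step count: 11. Longest linear sequence: 7 steps (steps 5–11, from 12 to 20).

The three steps most likely to fail:

**Step 11.** The pyranone-stabilised radical is an untested partner, zerovalent nickel may ionise the allylic propanoate of 19, and ligand control at C10 may be eroded by the resident stereocentres. The fallback sets out from 8 and comes back at 20, and replaces the radical coupling by a two-electron palladium dienolate alkenylation. Silylation of 8 with Et3SiOTf and Et3N gives the bis(triethylsilyl) dienol ether F1. Pd(OAc)2 and P(t-Bu)3 with ZnF2 and CsF in DMF then join its exocyclic carbon to 19 (oxidative addition to a divalent alkenylpalladium iodide, transmetalation of the fluoride-activated dienolate, reductive elimination), giving the O3-triethylsilyl ether F2 as both C10 epimers. HF·pyridine in THF removes the silyl group, and preparative HPLC separates 20 from its 10R epimer F3.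

**Step 3.** Neither the reactivity of propanal towards this new dienol ether under the chiral silicon Lewis acid nor the enantioselectivity is assured. The fallback sets out from 6 and 7 and comes back at 8, and uses resolution in place of asymmetric catalysis. BF3·OEt2 in CH2Cl2 at −78 °C adds 6 to 7 to give the racemic anti alcohol, that is 8 together with its (3R,4R)-enantiomer F4; syn isomers are removed by chromatography. Candida antarctica lipase B with vinyl acetate in tert-butyl methyl ether acetylates the 3R alcohol to the acetate F5 (the branched substituent is the larger group, so the fast-reacting enantiomer is 3R) and leaves 8, which is isolated by chromatography.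

**Step 9.** The anti sense at C16 rests on analogy, and the β-acyloxy aldehyde 17 can eliminate propanoic acid. The fallback sets out from 16 (bypassing 17) and comes back at 19, and uses the lithium dienolate with a silyl-protected aldehyde. Et3SiOTf and 2,6-lutidine convert 16 into the triethylsilyl ether aldehyde F6. Lithium dienolate 5, made from 4 with LiN(SiMe3)2 in THF at −78 °C, adds to F6 in a lateral aldol reaction to give the aldol adduct F7, with C15 set by Felkin control. Ac2O, pyridine and 4-(dimethylamino)pyridine give the acetate F8, HF·pyridine frees O13 to give the alcohol F9, and propanoyl chloride with pyridine gives 19. In either variant a minor C16 epimer is removed by chromatography at the alcohol stage.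

## Further compounds

F1 | step 11 | bis(triethylsilyl) dienol ether of 8, triethyl{[(2Z)-2-ethylidene-3,5-dimethyl-6-[(2S,3S)-3-(triethylsilyloxy)pentan-2-yl]-2H-pyran-4-yl]oxy}silane | C/C=C1\OC([C@@H](C)[C@@H](O[Si](CC)(CC)CC)CC)=C(C)C(O[Si](CC)(CC)CC)=C1C
F2 | step 11 | O3-triethylsilyl ether of 20, formed as both C10 epimers | CCC(=O)O[C@@H](/C(C)=C/C(C)c1oc([C@@H](C)[C@@H](O[Si](CC)(CC)CC)CC)c(C)c(=O)c1C)[C@H](C)[C@@H](OC(C)=O)[C@@H](C)c1oc(CC)c(C)c(=O)c1C
F3 | step 11 | 10R epimer of 20 | CCC(=O)O[C@@H](/C(C)=C/[C@@H](C)c1oc([C@@H](C)[C@@H](O)CC)c(C)c(=O)c1C)[C@H](C)[C@@H](OC(C)=O)[C@@H](C)c1oc(CC)c(C)c(=O)c1C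
F4 | step 3 | (3R,4R)-enantiomer of 8, 2-ethyl-6-[(2R,3R)-3-hydroxypentan-2-yl]-3,5-dimethyl-4H-pyran-4-one | CCc1oc([C@H](C)[C@H](O)CC)c(C)c(=O)c1C
F5 | step 3 | acetate of F4, (2R,3R)-2-(6-ethyl-3,5-dimethyl-4-oxo-4H-pyran-2-yl)pentan-3-yl acetate | CCc1oc([C@H](C)[C@H](OC(C)=O)CC)c(C)c(=O)c1C
F6 | step 9 | (2S,3R,4E)-5-iodo-2,4-dimethyl-3-(triethylsilyloxy)pent-4-enal | CC[Si](CC)(CC)O[C@@H](/C(C)=C/I)[C@H](C)C=O
F7 | step 9 | 13-O-triethylsilyl analogue of 18 (O15 free, no propanoate) | CC[Si](CC)(CC)O[C@@H](/C(C)=C/I)[C@H](C)[C@@H](O)[C@@H](C)c1oc(CC)c(C)c(=O)c1C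
F8 | step 9 | 15-O-acetyl derivative of F7 | CC[Si](CC)(CC)O[C@@H](/C(C)=C/I)[C@H](C)[C@@H](OC(C)=O)[C@@H](C)c1oc(CC)c(C)c(=O)c1C
F9 | step 9 | 13-hydroxy 15-acetate, 19 without its propanoyl group | O[C@@H](/C(C)=C/I)[C@H](C)[C@@H](OC(C)=O)[C@@H](C)c1oc(CC)c(C)c(=O)c1C
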